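(The data were generated by integration for substances that don't exist, and the scatter is random.)

Time first: the asked 40 h is twice the 20.0 h of the last reading in Tuesday's run, so we start from what each earlier run had reached by its end.

| setting | Tuesday's | Sunday's | Monday's | dawn | dusk | summer | winter |
|---|---|---|---|---|---|---|---|
| substrate | 0.15 M | 0.15 M | 0.15 M | 0.15 M | 0.15 M | 0.15 M | 0.15 M |
| coupling partner | 0.21 M | 0.48 M | 0.78 M | 0.250 M | 0.400 M | 0.600 M | 1.00 M |
| remark | run made earlier | run made earlier | run made earlier |  |  |  |  |
| time |  |  |  | 40 h | 40 h | 40 h | 40 h |

- Tuesday's (time / h: target / %): 5.00: 67.1; 10.0: 81.6; 15.0: 85.8; 20.0: 87.2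
- Sunday's (time / h: target / %): 5.00: 88.4; 10.0: 91.3; 15.0: 91.6; 20.0: 91.8
- Monday's (time / h: target / %): 1.50: 59.3; 4.00: 90.7; 8.00: 93.5; 20.0: 93.4

(standard deviation of a reading: 0.3 percentage points)

- amount of target at the end, in percent of the substrate charged for dawn, dusk, summer, winter, in this order
- how that number moves from the first to the last of them (falls, then rises / rises, then falls / hardly changes / falls all the way / rises all the way)

- "hardly changes" means that all values lie within two and a half points (for a concentration: within two and a half percent of the largest)

Monday's run reads 93.5% at 8.00 h and 93.4% at 20.0 h, and Sunday's run gains 0.2 percentage points over its last step, against a scatter of 0.3 points. We take both as flat, with no target being lost from them. Tuesday's run still moves: its last two equal steps gain 4.2 points and 1.4 points, the second a third of the first. If later steps keep shrinking so, it ends near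

0.333 per step, end value 87.9%.

Call the loss the part of the substrate charged that does not end as target. Tuesday's run loses 12.1% and Monday's run 6.60%. We go to logarithms to base ten:

log of the loss ratio = 0.263; log of the c(coupling partner) ratio = 0.570; n = 0.462.

This n is the loss exponent: the powers of ten by which the loss falls for each power of ten of c(coupling partner). Sunday's run took no part in it, so it can test it: n predicts a loss of 8.26%, and the reading leaves 8.20%.

Dawn holds more coupling partner than Tuesday's run, so we take plateaus at 40 h. Scaling Monday's loss by n gives our row:

dawn 88.8%; dusk 91.0%; summer 92.5%; winter 94.1%.

The weak link is Tuesday's end value, which rests on a small difference of two readings. Forged again from the two flat runs: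

n = 0.447; dawn 89.0%; winter 94.1%.

Dawn moves by 0.20 points, inside the scatter, so we keep our row, rising from dawn to winter.

The forecast, reckoned apart from ours, reads 88.9%, 91.2%, 92.7%, 94%, so rises all the way, in its words: “The yield rises throughout.”

The flask gives 88.5%, 90.5%, 92.3% and 94.5%: rises all the way.

    substrate + coupling partner → intermediate + by-product (k = 2.70 /M/h)
    intermediate → target (k = 1.10 /h)
    substrate + intermediate → side product (k = 1.40 /M/h)
    2 substrate → self-condensation product (k = 6.40 × 10⁻⁴ /M/h)

At dawn the intermediate has a half-life of 0.63 h by turning into target and 3.3 h by meeting substrate at its charged concentration, 5.24 times as long, and dawn ends with 88.5% target beside 11.5% side product. The loss exponent read from the results of dawn and winter is 0.532 against our 0.462, and our 0.462, carried from dawn's loss of 11.5%, gives winter 93.9% target where winter holds 94.5%.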